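## Retrosynthetic overview

1. The target is a (2S,3R,4R)-tetrahydrofuran whose ring B phenol is etherified by a (1S,2S)-threo guaiacylglycerol. The endgame only removes one silyl and two allyl ethers, with no acid and no hydrogenolysis.
2. Glycerol unit: the C1–C2 bond comes from an Evans syn aldol between the N-(aryloxyacetyl)oxazolidinone built on the ring B phenol and O-allylvanillin, followed by LiBH4 cleavage.
3. Tetrahydrofuran: the C2–O bond comes from quinone-methide etherification of a 1,4-diol. The bond between the benzylic carbinol carbon and C3 comes from an aldol of an (R)-β-benzyl-γ-butyrolactone enolate with O-silylvanillin.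
4. Lactone: Evans alkylation of an N-(3-arylpropanoyl)oxazolidinone (from ferulic acid) with tert-butyl bromoacetate, then reduction and lactonisation.
5. Ring order: γ-butyrolactone (temporary; made in step 5, opened in step 8), then the tetrahydrofuran (step 9). The three arenes are bought.

Conventions: ring A is the arene of the benzyl group, ring B the arene on the tetrahydrofuran, ring C the arene of the glycerol unit. Building blocks that end up in the carbon skeleton or serve as auxiliaries are numbered; protecting and activating reagents are named on the reagent line.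

## Route

Step 1
Reactants: 1 (E)-ferulic acid
Product: 2 3-(4-hydroxy-3-methoxyphenyl)propanoic acid
Conditions: H2 (1 atm), 10% Pd/C, MeOH, rt
Reagents that add atoms: none
Why: Catalytic alkene hydrogenation saturates only the cinnamate double bond and leaves the arene and the acid alone.

Step 2
Reactants: 2 3-(4-hydroxy-3-methoxyphenyl)propanoic acid
Product: 4 3-[4-(allyloxy)-3-methoxyphenyl]propanoic acid, via allyl ester 3 (not isolated)
Conditions: allyl bromide (2.5 equiv), K2CO3, acetone, reflux; concentrate; then 2 M NaOH, MeOH, 50 °C; then 1 M HCl to pH 2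
Reagents that add atoms: allyl bromide (C=CCBr); sodium hydroxide ([Na+].[OH-])
Why: Williamson O-allylation of phenoxide and carboxylate followed by saponification of the allyl ester leaves the aryl allyl ether, which tolerates all later base, hydride and mild acid steps and is removed at the end by palladium catalysis.

Step 3
Reactants: 4 3-[4-(allyloxy)-3-methoxyphenyl]propanoic acid; 5 (S)-4-benzyl-1,3-oxazolidin-2-one
Product: 7 (4S)-3-{3-[4-(allyloxy)-3-methoxyphenyl]propanoyl}-4-benzyl-1,3-oxazolidin-2-one, via mixed pivalic anhydride 6 (not isolated)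
Conditions: PivCl, Et3N, THF, −20 °C; then 5, LiCl, −20 °C to rt
Reagents that add atoms: none
Why: N-acylation of the oxazolidinone through the mixed anhydride occurs at the unhindered carbonyl and installs the Evans auxiliary.

Step 4
Reactants: 7 (4S)-3-{3-[4-(allyloxy)-3-methoxyphenyl]propanoyl}-4-benzyl-1,3-oxazolidin-2-one; 8 tert-butyl bromoacetate
Product: 10 tert-butyl (3R)-3-[4-(allyloxy)-3-methoxybenzyl]-4-[(4S)-4-benzyl-2-oxo-1,3-oxazolidin-3-yl]-4-oxobutanoate, via sodium Z-enolate 9 (not isolated)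
Conditions: NaN(SiMe3)2, THF, −78 °C; then 8, −78 to −40 °C
Reagents that add atoms: none
Why: In this Evans asymmetric alkylation the chelated Z-enolate is alkylated on the face opposite the auxiliary benzyl group, which sets the (R) centre that becomes C4 of the tetrahydrofuran.

Step 5
Reactants: 10 tert-butyl (3R)-3-[4-(allyloxy)-3-methoxybenzyl]-4-[(4S)-4-benzyl-2-oxo-1,3-oxazolidin-3-yl]-4-oxobutanoate
Product: 12 (4R)-4-[4-(allyloxy)-3-methoxybenzyl]dihydrofuran-2(3H)-one, via hydroxy tert-butyl ester 11 (not isolated)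
Conditions: LiBH4, MeOH (1 equiv), THF, 0 °C; aqueous work-up; then p-TsOH·H2O (10 mol%), toluene, 60 °C
Reagents that add atoms: none
Why: LiBH4 reductively cleaves the imide to the primary alcohol without touching the tert-butyl ester, and acid-catalysed lactonisation then closes the γ-butyrolactone without affecting the stereocentre.

Step 6
Reactants: 13 vanillin
Product: 14 4-(tert-butyldimethylsilyloxy)-3-methoxybenzaldehyde
Conditions: TBSCl, imidazole, CH2Cl2, rt
Reagents that add atoms: tert-butyldimethylsilyl chloride (CC(C)(C)[Si](C)(C)Cl)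
Why: Imidazole-promoted silylation gives a fluoride-labile phenol protecting group that is orthogonal to the allyl ether on ring A.

Step 7
Reactants: 12 (4R)-4-[4-(allyloxy)-3-methoxybenzyl]dihydrofuran-2(3H)-one; 14 4-(tert-butyldimethylsilyloxy)-3-methoxybenzaldehyde
Product: 16 (3S,4R)-4-[4-(allyloxy)-3-methoxybenzyl]-3-{[4-(tert-butyldimethylsilyloxy)-3-methoxyphenyl](hydroxy)methyl}dihydrofuran-2(3H)-one (both carbinol epimers), via lithium enolate 15 (not isolated)
Conditions: LiN(iPr)2, THF, −78 °C; then 14, −78 °C; AcOH quench at −78 °C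
Reagents that add atoms: none
Why: In this aldol addition the aldehyde attacks the lactone enolate anti to the C4 benzyl group, giving the 3,4-trans lactone that fixes C3 of the future tetrahydrofuran, while the carbinol centre forms as a mixture that is reset in step 9.

Step 8
Reactants: 16 (3S,4R)-aldol lactone
Product: 17 (2R,3R)-3-[4-(allyloxy)-3-methoxybenzyl]-2-{[4-(tert-butyldimethylsilyloxy)-3-methoxyphenyl](hydroxy)methyl}butane-1,4-diol (both carbinol epimers)
Conditions: LiBH4, THF, 0 °C to rt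
Reagents that add atoms: none
Why: Hydride reduction opens the lactone to the 1,4-diol without touching a stereocentre or the aryl silyl ether.

Step 9
Reactants: 17 (2R,3R)-silyl triol
Product: 19 [(2S,3R,4R)-4-[4-(allyloxy)-3-methoxybenzyl]-2-(4-hydroxy-3-methoxyphenyl)tetrahydrofuran-3-yl]methanol, via free phenol 18 (not isolated)
Conditions: Bu4NF, AcOH, THF, 0 °C; work-up; then CSA (10 mol%), CH2Cl2/THF (5:1), 0 °C to rt
Reagents that add atoms: none
Why: Fluoride frees the para-phenol, acid then ionises the benzylic alcohol of either epimer to a quinone methide, and the primary hydroxyl on the benzyl-bearing carbon adds reversibly (intramolecular 1,6-oxa-addition, cycloetherification) to give the thermodynamically preferred 2,3-trans aryl group, i.e. the (2S) centre.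

Step 10
Reactants: 19 tetrahydrofuran phenol; 20 ethyl bromoacetate
Product: 21 ethyl 2-{4-[(2S,3R,4R)-4-[4-(allyloxy)-3-methoxybenzyl]-3-(hydroxymethyl)tetrahydrofuran-2-yl]-2-methoxyphenoxy}acetate
Conditions: K2CO3, acetone, reflux
Reagents that add atoms: none
Why: In this Williamson ether synthesis carbonate deprotonates only the phenol, so the phenoxide is alkylated and the primary alcohol is not.

Step 11
Reactants: 21 hydroxy ester
Product: 22 ethyl 2-{4-[(2S,3R,4R)-4-[4-(allyloxy)-3-methoxybenzyl]-3-[(tert-butyldimethylsilyloxy)methyl]tetrahydrofuran-2-yl]-2-methoxyphenoxy}acetate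
Conditions: TBSCl, imidazole, DMF, rt
Reagents that add atoms: tert-butyldimethylsilyl chloride (CC(C)(C)[Si](C)(C)Cl)
Why: Silylation masks the only free hydroxyl so that it cannot be acylated in step 13 or borylated in step 15.

Step 12
Reactants: 22 silyl ether ester
Product: 23 2-{4-[(2S,3R,4R)-4-[4-(allyloxy)-3-methoxybenzyl]-3-[(tert-butyldimethylsilyloxy)methyl]tetrahydrofuran-2-yl]-2-methoxyphenoxy}acetic acid
Conditions: LiOH·H2O, THF/H2O (3:1), 0 °C to rt; then 0.5 M HCl to pH 4, 0 °C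
Reagents that add atoms: lithium hydroxide ([Li+].[OH-])
Why: Saponification of the activated aryloxyacetate is fast under conditions that leave the alkyl silyl ether, the allyl ether and the tetrahydrofuran intact.

Step 13
Reactants: 23 aryloxyacetic acid; 24 (R)-4-benzyl-1,3-oxazolidin-2-one
Product: 26 (4R)-4-benzyl-3-(2-{4-[(2S,3R,4R)-4-[4-(allyloxy)-3-methoxybenzyl]-3-[(tert-butyldimethylsilyloxy)methyl]tetrahydrofuran-2-yl]-2-methoxyphenoxy}acetyl)-1,3-oxazolidin-2-one, via mixed pivalic anhydride 25 (not isolated)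
Conditions: PivCl, Et3N, THF, −20 °C; then 24, LiCl, −20 °C to rt
Reagents that add atoms: none
Why: N-acylation through the mixed anhydride attaches the auxiliary that will control both glycerol stereocentres.

Step 14
Reactants: 13 vanillin
Product: 27 4-(allyloxy)-3-methoxybenzaldehyde
Conditions: allyl bromide, K2CO3, acetone, reflux
Reagents that add atoms: allyl bromide (C=CCBr)
Why: Williamson O-allylation gives ring C the same protecting group as ring A, so one operation frees both phenols at the end.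

Step 15
Reactants: 26 N-(aryloxyacetyl)oxazolidinone; 27 4-(allyloxy)-3-methoxybenzaldehyde
Product: 29 (4R)-3-[(2R,3S)-3-[4-(allyloxy)-3-methoxyphenyl]-2-{4-[(2S,3R,4R)-4-[4-(allyloxy)-3-methoxybenzyl]-3-[(tert-butyldimethylsilyloxy)methyl]tetrahydrofuran-2-yl]-2-methoxyphenoxy}-3-hydroxypropanoyl]-4-benzyl-1,3-oxazolidin-2-one, via dibutylboron Z-enolate 28 (not isolated)
Conditions: Bu2BOTf, iPr2NEt, CH2Cl2, −78 to 0 °C; then 27, −78 to 0 °C; then pH 7 phosphate buffer, MeOH, 30% H2O2, 0 °C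
Reagents that add atoms: none
Why: In this Evans syn aldol the Z-boron enolate reacts through a Zimmerman–Traxler chair with the auxiliary dipole opposed, the aldehyde adds to the face remote from the (R)-benzyl group, and both new centres are set as the (2R,3S) syn adduct, which is the (1S,2S)-threo arrangement after reduction.

Step 16
Reactants: 29 syn aldol adduct
Product: 30 (1S,2S)-1-[4-(allyloxy)-3-methoxyphenyl]-2-{4-[(2S,3R,4R)-4-[4-(allyloxy)-3-methoxybenzyl]-3-[(tert-butyldimethylsilyloxy)methyl]tetrahydrofuran-2-yl]-2-methoxyphenoxy}propane-1,3-diol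
Conditions: LiBH4, MeOH (1 equiv), THF, 0 °C
Reagents that add atoms: none
Why: Hydride attacks the exocyclic imide carbonyl (reductive auxiliary removal) and gives the primary alcohol directly without disturbing either new stereocentre.

Step 17
Reactants: 30 silyl-protected diol
Product: 31 (1S,2S)-1-[4-(allyloxy)-3-methoxyphenyl]-2-{4-[(2S,3R,4R)-4-[4-(allyloxy)-3-methoxybenzyl]-3-(hydroxymethyl)tetrahydrofuran-2-yl]-2-methoxyphenoxy}propane-1,3-diol
Conditions: Bu4NF, AcOH, THF, rt
Reagents that add atoms: none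
Why: Buffered fluoride desilylation removes the alkyl silyl ether under near-neutral conditions that cannot ionise either benzylic C–O bond.

Step 18
Reactants: 31 bis(allyl ether)
Product: 32 (1S,2S)-1-(4-hydroxy-3-methoxyphenyl)-2-{4-[(2S,3R,4R)-4-(4-hydroxy-3-methoxybenzyl)-3-(hydroxymethyl)tetrahydrofuran-2-yl]-2-methoxyphenoxy}propane-1,3-diol
Conditions: Pd(PPh3)4 (5 mol%), morpholine (10 equiv), THF, rt
Reagents that add atoms: none
Why: In this Tsuji–Trost deallylation zerovalent palladium ionises each aryl allyl ether to a π-allyl complex that morpholine traps, freeing both phenols without acid, base or hydrogen near the benzylic alcohol and the benzylic ether.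

## Compound list

1 | (E)-ferulic acid | COc1cc(/C=C/C(=O)O)ccc1O | starting material
2 | 3-(4-hydroxy-3-methoxyphenyl)propanoic acid | COc1cc(CCC(=O)O)ccc1O | intermediate
3 | allyl 3-[4-(allyloxy)-3-methoxyphenyl]propanoate | COc1cc(CCC(=O)OCC=C)ccc1OCC=C | intermediate
4 | 3-[4-(allyloxy)-3-methoxyphenyl]propanoic acid | COc1cc(CCC(=O)O)ccc1OCC=C | intermediate
5 | (S)-4-benzyl-1,3-oxazolidin-2-one | O=C1N[C@@H](Cc2ccccc2)CO1 | starting material
6 | mixed anhydride of 4 and pivalic acid | COc1cc(CCC(=O)OC(=O)C(C)(C)C)ccc1OCC=C | intermediate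
7 | (4S)-3-{3-[4-(allyloxy)-3-methoxyphenyl]propanoyl}-4-benzyl-1,3-oxazolidin-2-one | COc1cc(CCC(=O)N2[C@@H](Cc3ccccc3)COC2=O)ccc1OCC=C | intermediate
8 | tert-butyl bromoacetate | CC(C)(C)OC(=O)CBr | starting material
9 | sodium (Z)-enolate of 7 | [Na+].[O-]/C(=C\Cc1ccc(OCC=C)c(OC)c1)N1[C@@H](Cc2ccccc2)COC1=O | intermediate
10 | tert-butyl (3R)-3-[4-(allyloxy)-3-methoxybenzyl]-4-[(4S)-4-benzyl-2-oxo-1,3-oxazolidin-3-yl]-4-oxobutanoate | COc1cc(C[C@H](CC(=O)OC(C)(C)C)C(=O)N2[C@@H](Cc3ccccc3)COC2=O)ccc1OCC=C | intermediate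
11 | tert-butyl (3R)-4-[4-(allyloxy)-3-methoxyphenyl]-3-(hydroxymethyl)butanoate | COc1cc(C[C@H](CC(=O)OC(C)(C)C)CO)ccc1OCC=C | intermediate
12 | (4R)-4-[4-(allyloxy)-3-methoxybenzyl]dihydrofuran-2(3H)-one | COc1cc(C[C@H]2COC(=O)C2)ccc1OCC=C | intermediate
13 | vanillin | COc1cc(C=O)ccc1O | starting material
14 | 4-(tert-butyldimethylsilyloxy)-3-methoxybenzaldehyde | COc1cc(C=O)ccc1O[Si](C)(C)C(C)(C)C | intermediate
15 | lithium enolate of 12 | [Li+].[O-]C1=C[C@@H](Cc2ccc(OCC=C)c(OC)c2)CO1 | intermediate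
16 | (3S,4R)-4-[4-(allyloxy)-3-methoxybenzyl]-3-{[4-(tert-butyldimethylsilyloxy)-3-methoxyphenyl](hydroxy)methyl}dihydrofuran-2(3H)-one, both carbinol epimers | O=C1OC[C@H](Cc2ccc(OCC=C)c(OC)c2)[C@H]1C(O)c1ccc(O[Si](C)(C)C(C)(C)C)c(OC)c1 | intermediate
17 | (2R,3R)-3-[4-(allyloxy)-3-methoxybenzyl]-2-{[4-(tert-butyldimethylsilyloxy)-3-methoxyphenyl](hydroxy)methyl}butane-1,4-diol, both carbinol epimers | OC[C@H](Cc1ccc(OCC=C)c(OC)c1)[C@H](CO)C(O)c1ccc(O[Si](C)(C)C(C)(C)C)c(OC)c1 | intermediate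
18 | (2R,3R)-3-[4-(allyloxy)-3-methoxybenzyl]-2-[hydroxy(4-hydroxy-3-methoxyphenyl)methyl]butane-1,4-diol, both carbinol epimers | OC[C@H](Cc1ccc(OCC=C)c(OC)c1)[C@H](CO)C(O)c1ccc(O)c(OC)c1 | intermediate
19 | [(2S,3R,4R)-4-[4-(allyloxy)-3-methoxybenzyl]-2-(4-hydroxy-3-methoxyphenyl)tetrahydrofuran-3-yl]methanol | COc1cc(C[C@H]2CO[C@H](c3ccc(O)c(OC)c3)[C@H]2CO)ccc1OCC=C | intermediate
20 | ethyl bromoacetate | CCOC(=O)CBr | starting material
21 | ethyl 2-{4-[(2S,3R,4R)-4-[4-(allyloxy)-3-methoxybenzyl]-3-(hydroxymethyl)tetrahydrofuran-2-yl]-2-methoxyphenoxy}acetate | COc1cc(C[C@H]2CO[C@H](c3ccc(OCC(=O)OCC)c(OC)c3)[C@H]2CO)ccc1OCC=C | intermediate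
22 | ethyl 2-{4-[(2S,3R,4R)-4-[4-(allyloxy)-3-methoxybenzyl]-3-[(tert-butyldimethylsilyloxy)methyl]tetrahydrofuran-2-yl]-2-methoxyphenoxy}acetate | COc1cc(C[C@H]2CO[C@H](c3ccc(OCC(=O)OCC)c(OC)c3)[C@H]2CO[Si](C)(C)C(C)(C)C)ccc1OCC=C | intermediate
23 | 2-{4-[(2S,3R,4R)-4-[4-(allyloxy)-3-methoxybenzyl]-3-[(tert-butyldimethylsilyloxy)methyl]tetrahydrofuran-2-yl]-2-methoxyphenoxy}acetic acid | COc1cc(C[C@H]2CO[C@H](c3ccc(OCC(=O)O)c(OC)c3)[C@H]2CO[Si](C)(C)C(C)(C)C)ccc1OCC=C | intermediate
24 | (R)-4-benzyl-1,3-oxazolidin-2-one | O=C1N[C@H](Cc2ccccc2)CO1 | starting material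
25 | mixed anhydride of 23 and pivalic acid | COc1cc(C[C@H]2CO[C@H](c3ccc(OCC(=O)OC(=O)C(C)(C)C)c(OC)c3)[C@H]2CO[Si](C)(C)C(C)(C)C)ccc1OCC=C | intermediate
26 | (4R)-4-benzyl-3-(2-{4-[(2S,3R,4R)-4-[4-(allyloxy)-3-methoxybenzyl]-3-[(tert-butyldimethylsilyloxy)methyl]tetrahydrofuran-2-yl]-2-methoxyphenoxy}acetyl)-1,3-oxazolidin-2-one | COc1cc(C[C@H]2CO[C@H](c3ccc(OCC(=O)N4[C@H](Cc5ccccc5)COC4=O)c(OC)c3)[C@H]2CO[Si](C)(C)C(C)(C)C)ccc1OCC=C | intermediate
27 | 4-(allyloxy)-3-methoxybenzaldehyde | COc1cc(C=O)ccc1OCC=C | intermediate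
28 | dibutylboron (Z)-enolate of 26 | COc1cc(C[C@H]2CO[C@H](c3ccc(O/C=C(\OB(CCCC)CCCC)N4[C@H](Cc5ccccc5)COC4=O)c(OC)c3)[C@H]2CO[Si](C)(C)C(C)(C)C)ccc1OCC=C | intermediate
29 | (4R)-3-[(2R,3S)-3-[4-(allyloxy)-3-methoxyphenyl]-2-{4-[(2S,3R,4R)-4-[4-(allyloxy)-3-methoxybenzyl]-3-[(tert-butyldimethylsilyloxy)methyl]tetrahydrofuran-2-yl]-2-methoxyphenoxy}-3-hydroxypropanoyl]-4-benzyl-1,3-oxazolidin-2-one | COc1cc(C[C@H]2CO[C@H](c3ccc(O[C@@H](C(=O)N4[C@H](Cc5ccccc5)COC4=O)[C@@H](O)c6ccc(OCC=C)c(OC)c6)c(OC)c3)[C@H]2CO[Si](C)(C)C(C)(C)C)ccc1OCC=C | intermediate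
30 | (1S,2S)-1-[4-(allyloxy)-3-methoxyphenyl]-2-{4-[(2S,3R,4R)-4-[4-(allyloxy)-3-methoxybenzyl]-3-[(tert-butyldimethylsilyloxy)methyl]tetrahydrofuran-2-yl]-2-methoxyphenoxy}propane-1,3-diol | COc1cc(C[C@H]2CO[C@H](c3ccc(O[C@@H](CO)[C@@H](O)c4ccc(OCC=C)c(OC)c4)c(OC)c3)[C@H]2CO[Si](C)(C)C(C)(C)C)ccc1OCC=C | intermediate
31 | (1S,2S)-1-[4-(allyloxy)-3-methoxyphenyl]-2-{4-[(2S,3R,4R)-4-[4-(allyloxy)-3-methoxybenzyl]-3-(hydroxymethyl)tetrahydrofuran-2-yl]-2-methoxyphenoxy}propane-1,3-diol | COc1cc(C[C@H]2CO[C@H](c3ccc(O[C@@H](CO)[C@@H](O)c4ccc(OCC=C)c(OC)c4)c(OC)c3)[C@H]2CO)ccc1OCC=C | intermediate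
32 | (1S,2S)-1-(4-hydroxy-3-methoxyphenyl)-2-{4-[(2S,3R,4R)-4-(4-hydroxy-3-methoxybenzyl)-3-(hydroxymethyl)tetrahydrofuran-2-yl]-2-methoxyphenoxy}propane-1,3-diol | COc1cc(C[C@H]2CO[C@H](c3ccc(O[C@@H](CO)[C@@H](O)c4ccc(O)c(OC)c4)c(OC)c3)[C@H]2CO)ccc1O | target

## Step count and risks

Total steps: 18. Longest linear sequence: 16 steps (steps 1–5, 7–13 and 15–18, from ferulic acid); steps 6 and 14 are one-step side branches from vanillin.

The three steps most likely to fail:

**Step 7 (lactone aldol).** The lithium aldolate of an electron-rich aryl aldehyde can revert on warming, which costs conversion. The fallback sets out from 12 and comes back at 16. Lactone 12 is deprotonated with LiN(iPr)2 and silylated with Me3SiCl in THF at −78 °C to give the trimethylsilyl ketene acetal F1. A BF3·OEt2-promoted Mukaiyama aldol addition of F1 to aldehyde 14 in CH2Cl2 at −78 °C, followed by aqueous work-up, gives 16. The C–C bond forms irreversibly under non-basic conditions, again anti to the benzyl group.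

**Step 9 (desilylation and quinone-methide ring closure).** The free quinone methide can oligomerise, or ring A can attack it in a Friedel–Crafts sense to give an aryltetralin. The fallback sets out from 17 and comes back at 19, with the two operations in the opposite order. Silyl ether 17 is cyclised directly with CSA (10 mol%) in CH2Cl2 at 0 °C through the para-silyloxybenzylic cation, so no free quinone methide is formed. This gives the silylated tetrahydrofuran F2 with the same 2,3-trans preference. Bu4NF/AcOH in THF then converts F2 into 19.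

**Step 15 (Evans aldol on the advanced imide).** The risk is incomplete enolisation or an eroded diastereomer ratio on a substrate with several Lewis-basic sites. The fallback sets out from 22 and comes back at 30, bypassing 23, 25, 26, 28 and 29.
- Ester 22 is deprotonated with LiN(iPr)2 in THF at −78 °C and added to aldehyde 27, giving the β-hydroxy ester diastereomer mixture F3.
- Dess–Martin periodinane (NaHCO3, CH2Cl2) oxidises F3 to the configurationally labile α-aryloxy β-keto ester F4.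
- Asymmetric transfer hydrogenation with dynamic kinetic resolution (RuCl(p-cymene)[(R,R)-TsDPEN], HCO2H/Et3N 5:2, CH2Cl2, 30 °C) converts F4 into the syn (2R,3S) β-hydroxy ester F5. The choice of the (R,R) ligand is by analogy with simple aryl ketone reductions, and the configuration of F5 should be confirmed before going on.
- LiBH4 in THF at 0 °C reduces the ester of F5 to diol 30.

Further compounds
F1 | step 7 | {[(4R)-4-[4-(allyloxy)-3-methoxybenzyl]-4,5-dihydrofuran-2-yl]oxy}trimethylsilane | C[Si](C)(C)OC1=C[C@@H](Cc2ccc(OCC=C)c(OC)c2)CO1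
F2 | step 9 | [(2S,3R,4R)-4-[4-(allyloxy)-3-methoxybenzyl]-2-[4-(tert-butyldimethylsilyloxy)-3-methoxyphenyl]tetrahydrofuran-3-yl]methanol | COc1cc(C[C@H]2CO[C@H](c3ccc(O[Si](C)(C)C(C)(C)C)c(OC)c3)[C@H]2CO)ccc1OCC=C
F3 | step 15 | ethyl 3-[4-(allyloxy)-3-methoxyphenyl]-2-{4-[(2S,3R,4R)-4-[4-(allyloxy)-3-methoxybenzyl]-3-[(tert-butyldimethylsilyloxy)methyl]tetrahydrofuran-2-yl]-2-methoxyphenoxy}-3-hydroxypropanoate, diastereomer mixture at C2 and C3 | COc1cc(C[C@H]2CO[C@H](c3ccc(OC(C(=O)OCC)C(O)c4ccc(OCC=C)c(OC)c4)c(OC)c3)[C@H]2CO[Si](C)(C)C(C)(C)C)ccc1OCC=C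
F4 | step 15 | ethyl 3-[4-(allyloxy)-3-methoxyphenyl]-2-{4-[(2S,3R,4R)-4-[4-(allyloxy)-3-methoxybenzyl]-3-[(tert-butyldimethylsilyloxy)methyl]tetrahydrofuran-2-yl]-2-methoxyphenoxy}-3-oxopropanoate, epimers at C2 | COc1cc(C[C@H]2CO[C@H](c3ccc(OC(C(=O)OCC)C(=O)c4ccc(OCC=C)c(OC)c4)c(OC)c3)[C@H]2CO[Si](C)(C)C(C)(C)C)ccc1OCC=C
F5 | step 15 | ethyl (2R,3S)-3-[4-(allyloxy)-3-methoxyphenyl]-2-{4-[(2S,3R,4R)-4-[4-(allyloxy)-3-methoxybenzyl]-3-[(tert-butyldimethylsilyloxy)methyl]tetrahydrofuran-2-yl]-2-methoxyphenoxy}-3-hydroxypropanoate | COc1cc(C[C@H]2CO[C@H](c3ccc(O[C@@H](C(=O)OCC)[C@@H](O)c4ccc(OCC=C)c(OC)c4)c(OC)c3)[C@H]2CO[Si](C)(C)C(C)(C)C)ccc1OCC=C
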